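**Retrosynthetic overview**

1. The target is a depsidone. Ring A (four oxygens, one prenyl group, fused 2,2-dimethylpyran) and ring B are joined by a diaryl ether oxygen and an aryl ester that together close a seven-membered lactone. The last disconnections are the ring B methyl ether ortho to the carbonyl and then the lactone C–O bond, from the ring A hydroxyl next to the ether oxygen onto a ring B carboxyl. The carboxyl is carried as a 2-(trimethylsilyl)ethyl (TMSE) ester, because a methyl ester cannot be transesterified into the aryl lactone and is too hindered to saponify.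
2. Key disconnection: ring B is taken apart completely. Its carbons run C(OH)–C(prenyl)–C(OAr)–C(CO2R)–C(OMe)–CH, so the prenyl carbon lies between the hydroxyl carbon and the aryloxy carbon and the carboxyl carbon is para to the hydroxyl. A vinylketene bearing CO2R and 1-methoxyvinyl on the ketene carbon (from Wolff rearrangement of a diazo keto ester) adding to a ring A aryl prenylethynyl ether leaves exactly this pattern, and the crowded ether oxygen enters as an unhindered ynol ether.
3. Ring A phenol: symmetric 2,5-bis(methoxymethoxy)-3,6-diprenyl-1,4-benzoquinone isomerises under base to the 6-hydroxychromene, which closes the pyran ring on one prenyl group and frees the para oxygen as the phenol. The quinone comes from 1,2,4,5-tetramethoxybenzene by double prenylation, oxidative demethylation and methyl-to-MOM exchange.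
4. Order of ring formation: ring A is bought, then the pyran ring (step 5), ring B (step 11), the lactone ring (step 14).

Key step: step 11

Remark: the target has no stereocentre, so the route sets none. The ring A hydroquinone freed in step 12 is air-sensitive and is handled under argon until the lactone is closed.

**Route**

Step 1
Reactants: 1 1,2,4,5-tetramethoxybenzene; 2 prenyl bromide (1-bromo-3-methylbut-2-ene)
Product: 4 1,2,4,5-tetramethoxy-3,6-bis(3-methylbut-2-enyl)benzene, via dilithiated arene 3 (not isolated)
Conditions: n-BuLi (2.5 equiv), TMEDA, Et2O/hexane, 0 °C to rt; then CuBr·SMe2 (10 mol %), 2 (2.6 equiv), −78 °C to rt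
Reagents that add atoms: none
Why: Double directed ortho-metalation should remove both ring hydrogens, each of which lies between two methoxy groups, and copper-catalysed SN2 allylation of the aryllithium with prenyl bromide should give the unrearranged prenyl groups.

Step 2
Reactants: 4 1,2,4,5-tetramethoxy-3,6-bis(3-methylbut-2-enyl)benzene
Product: 5 2,5-dimethoxy-3,6-bis(3-methylbut-2-enyl)cyclohexa-2,5-diene-1,4-dione
Conditions: (NH4)2Ce(NO3)6 (2.5 equiv), MeCN/H2O, 0 °C
Reagents that add atoms: water, O
Why: Oxidative demethylation of a para-dimethoxyarene (two one-electron oxidations, ipso attack of water, loss of methanol) should give the para-quinone under conditions that prenyl side chains are known to survive, and either para pair of the four equivalent methoxy groups leads to the same quinone.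

Step 3
Reactants: 5 2,5-dimethoxy-3,6-bis(3-methylbut-2-enyl)cyclohexa-2,5-diene-1,4-dione
Product: 6 2,5-dihydroxy-3,6-bis(3-methylbut-2-enyl)cyclohexa-2,5-diene-1,4-dione
Conditions: NaOH (2 M aq.), MeOH/THF, 0 °C to rt, Ar; then 1 M HCl, 0 °C
Reagents that add atoms: sodium hydroxide, [Na+].[OH-]
Why: Hydrolysis of the vinylogous methyl esters by conjugate addition–elimination of hydroxide should give the hydroxyquinone dianion, which is inert to further base and is released by cold acidification mild enough not to cyclise the prenyl groups.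

Step 4
Reactants: 6 2,5-dihydroxy-3,6-bis(3-methylbut-2-enyl)cyclohexa-2,5-diene-1,4-dione
Product: 7 2,5-bis(methoxymethoxy)-3,6-bis(3-methylbut-2-enyl)cyclohexa-2,5-diene-1,4-dione
Conditions: MOMCl (2.5 equiv), iPr2NEt, CH2Cl2, 0 °C
Reagents that add atoms: chloromethyl methyl ether (MOMCl), COCCl
Why: O-alkylation of the vinylogous acid with MOMCl and an amine base should give the 2,5-diether of the para-quinone, the more stable of the possible quinone ethers, with the two acetal groups on the para pair of oxygens that later flank the pyran and the lactone.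

Step 5
Reactants: 7 2,5-bis(methoxymethoxy)-3,6-bis(3-methylbut-2-enyl)cyclohexa-2,5-diene-1,4-dione
Product: 9 5,8-bis(methoxymethoxy)-2,2-dimethyl-7-(3-methylbut-2-enyl)-2H-chromen-6-ol (ring A phenol), via ortho-quinone methide 8 (not isolated)
Conditions: pyridine, 115 °C, Ar
Reagents that add atoms: none
Why: Base-induced tautomerisation of a prenylquinone (deprotonation of the allylic CH2 through the vinylogous carbonyl) should give the ortho-quinone methide, which closes the pyran ring by oxa-6-pi electrocyclisation and aromatises (the known quinone-to-chromenol isomerisation); the two prenyl groups are equivalent by symmetry and the second cannot react once the quinone is consumed.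

Step 6
Reactants: 9 ring A phenol; 10 trichloroethylene
Product: 11 (E)-1,2-dichlorovinyl ether of the ring A phenol
Conditions: K2CO3, DMF, 70 °C
Reagents that add atoms: none
Why: Base converts trichloroethylene into dichloroacetylene, to which the phenoxide adds anti to give the (E)-1,2-dichlorovinyl ether, a standard O-vinylation of phenols that tolerates two ortho substituents.

Step 7
Reactants: 11 (E)-1,2-dichlorovinyl ether of the ring A phenol; 2 prenyl bromide
Product: 14 5,8-bis(methoxymethoxy)-2,2-dimethyl-7-(3-methylbut-2-enyl)-6-[(5-methylhex-4-en-1-yn-1-yl)oxy]-2H-chromene (ring A aryl prenylethynyl ether), via chloroethynyl ether 12 (not isolated), via lithium aryloxyacetylide 13 (not isolated)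
Conditions: n-BuLi (2.05 equiv), THF, −78 to −40 °C; then CuI (10 mol %), 2, −40 to 0 °C
Reagents that add atoms: none
Why: Dehydrochlorination to the chloroalkyne and chlorine–lithium exchange (the dichlorovinyl ether route to alkynyl ethers) give the lithium aryloxyacetylide, whose copper-catalysed SN2 alkylation at the primary carbon of prenyl bromide should give the skipped enyne, and the exact two equivalents of n-BuLi leave no base to deprotonate its doubly activated CH2.

Step 8
Reactants: 15 methyl 2-methoxyacrylate
Product: 16 2-methoxyacrylic acid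
Conditions: LiOH·H2O, THF/H2O, 0 °C to rt; then 1 M HCl to pH 3, 0 °C
Reagents that add atoms: lithium hydroxide, [Li+].[OH-]
Why: Saponification of the methyl ester (BAc2) should proceed normally, and the captodative enol ether resists hydrolysis during the brief cold acidification.

Step 9
Reactants: 16 2-methoxyacrylic acid; 17 Meldrum's acid (2,2-dimethyl-1,3-dioxane-4,6-dione); 18 2-(trimethylsilyl)ethanol
Product: 21 2-(trimethylsilyl)ethyl 4-methoxy-3-oxopent-4-enoate, via acyl Meldrum's acid 19 (not isolated), via acylketene 20 (not isolated)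
Conditions: DCC, DMAP, CH2Cl2, 0 °C to rt; filter; then 18, PhMe, 80 °C
Reagents that add atoms: none
Why: Carbodiimide C-acylation of Meldrum's acid followed by thermal loss of acetone and CO2 to an acylketene that the alcohol traps is the acyl Meldrum's acid route to beta-keto esters, and it installs the TMSE ester that fluoride can later cleave at silicon instead of at the crowded carbonyl.

Step 10
Reactants: 21 2-(trimethylsilyl)ethyl 4-methoxy-3-oxopent-4-enoate
Product: 22 2-(trimethylsilyl)ethyl 2-diazo-4-methoxy-3-oxopent-4-enoate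
Conditions: p-ABSA, Et3N, MeCN, 0 °C to rt
Reagents that add atoms: 4-acetamidobenzenesulfonyl azide (p-ABSA), CC(=O)Nc1ccc(cc1)S(=O)(=O)N=[N+]=[N-]
Why: Regitz diazo transfer from a sulfonyl azide to the active methylene of a beta-keto ester under amine base is general and leaves the enol ether untouched.

Step 11
Reactants: 14 ring A aryl prenylethynyl ether; 22 2-(trimethylsilyl)ethyl 2-diazo-4-methoxy-3-oxopent-4-enoate
Product: 27 2-(trimethylsilyl)ethyl 2-{[5,8-bis(methoxymethoxy)-2,2-dimethyl-7-(3-methylbut-2-enyl)-2H-chromen-6-yl]oxy}-4-hydroxy-6-methoxy-3-(3-methylbut-2-enyl)benzoate, via vinylketene 23 (not isolated), via vinylcyclobutenone 24 (not isolated), via dienylketene 25 (not isolated), via cyclohexadienone 26 (not isolated)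
Conditions: hν (365 nm), ClCH2CH2Cl, rt, slow addition of 22 (1.5 equiv); then 80 °C
Reagents that add atoms: none
Why: Proposed new method: irradiation should expel N2 from 22 with 1,2-shift of the 1-methoxyvinyl group (Wolff rearrangement) to give vinylketene 23, whose carbonyl carbon is attacked by the nucleophilic, prenyl-bearing carbon of ynol ether 14 so that a [2+2] cycloaddition closes vinylcyclobutenone 24. Warming opens 24 by 4-pi electrocyclic cleavage to dienylketene 25, which closes ring B by a 6-pi electrocyclisation between the ketene carbon and the CH2 terminus of the methoxyvinyl group and then tautomerises (26 to 27), three ring B C–C bonds being formed in all. The closest known reaction type is the Danheiser benzannulation in its Wolff variant, established for alpha-diazo ketones with alkyl and silyl alkynyl ethers; a ketene that also carries an ester, and an aryl alkynyl ether as partner, have not been shown in it, hence the label. No stereocentre is formed, since the quaternary carbon of racemic 24 disappears on ring opening. The step needs regiocontrol in the [2+2] addition, which the polarised ynol ether supplies (its oxygen-bearing carbon bonds to the ketene alpha carbon, so prenyl ends between C–OH and C–OAr), and it needs C–C instead of C–O ring closure, which is expected because an ester carbonyl is a poor oxa-diene terminus and because ring opening of 24 is reversible while only the carbocyclic 6-pi closure ends in an aromatic ring. Slow addition of 22 keeps the ketene dilute, and the hindered diaryl ether C–O bond is already present in 14.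

Step 12
Reactants: 27 benzannulation product (TMSE ester, two MOM ethers)
Product: 28 2-(trimethylsilyl)ethyl 2-{[5,8-dihydroxy-2,2-dimethyl-7-(3-methylbut-2-enyl)-2H-chromen-6-yl]oxy}-4-hydroxy-6-methoxy-3-(3-methylbut-2-enyl)benzoate
Conditions: HCl (1 M in MeOH, degassed), 0 °C to rt, Ar
Reagents that add atoms: none
Why: Acid-catalysed acetal exchange of the aryl MOM ethers with methanol under mild conditions commonly used beside prenyl groups and chromenes should free both ring A hydroxyls, while the TMSE ester is stable to dilute acid.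

Step 13
Reactants: 28 triol TMSE ester
Product: 29 2-{[5,8-dihydroxy-2,2-dimethyl-7-(3-methylbut-2-enyl)-2H-chromen-6-yl]oxy}-4-hydroxy-6-methoxy-3-(3-methylbut-2-enyl)benzoic acid
Conditions: TBAF (4 equiv), THF, 0 °C, Ar; then cold dilute HCl to pH 4
Reagents that add atoms: none
Why: Fluoride attacks silicon and the ester fragments by beta-elimination to ethylene and Me3SiF, so the di-ortho-substituted carboxyl is freed without attack at its carbonyl, and the electron-rich acid is protonated only at work-up and used at once to avoid decarboxylation.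

Step 14
Reactants: 29 triol acid
Product: 30 depsidone methyl ether (the target with OMe in place of the ring B hydroxyl ortho to the lactone carbonyl)
Conditions: EDC·HCl, CH2Cl2/THF (0.002 M), 0 °C to rt, Ar
Reagents that add atoms: none
Why: Carbodiimide activation of the acid and attack of the ring A hydroxyl ortho to the ether oxygen should close the seven-membered lactone (depsidone lactonisation), since the other two hydroxyls cannot reach the carboxyl within the molecule and high dilution suppresses intermolecular esters.

Step 15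
Reactants: 30 depsidone methyl ether
Product: 31 CNP0263700.0 (target)
Conditions: MgI2·OEt2 (4 equiv), PhMe/Et2O, 60 °C; then dilute HCl
Reagents that add atoms: none
Why: Chelation-controlled demethylation should cleave only the ether ortho to the carbonyl, because MgI2 binds the lactone carbonyl and that methoxy oxygen while iodide removes the methyl group as MeI, under conditions mild enough for the prenyl groups and the chromene.

**Compound list**

1 | 1,2,4,5-tetramethoxybenzene | COc1cc(OC)c(OC)cc1OC | starting material
2 | prenyl bromide (1-bromo-3-methylbut-2-ene) | CC(C)=CCBr | starting material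
3 | 3,6-dilithio-1,2,4,5-tetramethoxybenzene | [Li]c1c(OC)c(OC)c([Li])c(OC)c1OC | intermediate (not isolated)
4 | 1,2,4,5-tetramethoxy-3,6-bis(3-methylbut-2-enyl)benzene | COc1c(CC=C(C)C)c(OC)c(OC)c(CC=C(C)C)c1OC | intermediate
5 | 2,5-dimethoxy-3,6-bis(3-methylbut-2-enyl)cyclohexa-2,5-diene-1,4-dione | COC1=C(CC=C(C)C)C(=O)C(OC)=C(CC=C(C)C)C1=O | intermediate
6 | 2,5-dihydroxy-3,6-bis(3-methylbut-2-enyl)cyclohexa-2,5-diene-1,4-dione | OC1=C(CC=C(C)C)C(=O)C(O)=C(CC=C(C)C)C1=O | intermediate
7 | 2,5-bis(methoxymethoxy)-3,6-bis(3-methylbut-2-enyl)cyclohexa-2,5-diene-1,4-dione | COCOC1=C(CC=C(C)C)C(=O)C(OCOC)=C(CC=C(C)C)C1=O | intermediate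
8 | ortho-quinone methide tautomer of 7 (4-hydroxy-3,6-bis(methoxymethoxy)-2-(3-methylbut-2-enylidene)-5-(3-methylbut-2-enyl)cyclohexa-3,5-dienone) | O=C1C(OCOC)=C(CC=C(C)C)C(O)=C(OCOC)C1=CC=C(C)C | intermediate (not isolated)
9 | 5,8-bis(methoxymethoxy)-2,2-dimethyl-7-(3-methylbut-2-enyl)-2H-chromen-6-ol (ring A phenol) | Oc1c(CC=C(C)C)c(OCOC)c2OC(C)(C)C=Cc2c1OCOC | intermediate
10 | trichloroethylene | ClC=C(Cl)Cl | starting material
11 | 6-[(E)-1,2-dichlorovinyloxy]-5,8-bis(methoxymethoxy)-2,2-dimethyl-7-(3-methylbut-2-enyl)-2H-chromene | Cl/C=C(/Cl)Oc1c(CC=C(C)C)c(OCOC)c2OC(C)(C)C=Cc2c1OCOC | intermediate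
12 | 6-(chloroethynyloxy)-5,8-bis(methoxymethoxy)-2,2-dimethyl-7-(3-methylbut-2-enyl)-2H-chromene | ClC#COc1c(CC=C(C)C)c(OCOC)c2OC(C)(C)C=Cc2c1OCOC | intermediate (not isolated)
13 | lithium acetylide of the ring A ethynyl ether | [Li]C#COc1c(CC=C(C)C)c(OCOC)c2OC(C)(C)C=Cc2c1OCOC | intermediate (not isolated)
14 | 5,8-bis(methoxymethoxy)-2,2-dimethyl-7-(3-methylbut-2-enyl)-6-[(5-methylhex-4-en-1-yn-1-yl)oxy]-2H-chromene (ring A aryl prenylethynyl ether) | CC(C)=CCC#COc1c(CC=C(C)C)c(OCOC)c2OC(C)(C)C=Cc2c1OCOC | intermediate
15 | methyl 2-methoxyacrylate | COC(=C)C(=O)OC | starting material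
16 | 2-methoxyacrylic acid | COC(=C)C(=O)O | intermediate
17 | Meldrum's acid (2,2-dimethyl-1,3-dioxane-4,6-dione) | CC1(C)OC(=O)CC(=O)O1 | starting material
18 | 2-(trimethylsilyl)ethanol | C[Si](C)(C)CCO | starting material
19 | 5-(1-hydroxy-2-methoxyprop-2-enylidene)-2,2-dimethyl-1,3-dioxane-4,6-dione (acyl Meldrum's acid, enol form) | COC(=C)C(O)=C1C(=O)OC(C)(C)OC1=O | intermediate (not isolated)
20 | 4-methoxypenta-1,4-diene-1,3-dione (acylketene) | COC(=C)C(=O)C=C=O | intermediate (not isolated)
21 | 2-(trimethylsilyl)ethyl 4-methoxy-3-oxopent-4-enoate | COC(=C)C(=O)CC(=O)OCC[Si](C)(C)C | intermediate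
22 | 2-(trimethylsilyl)ethyl 2-diazo-4-methoxy-3-oxopent-4-enoate | COC(=C)C(=O)C(=[N+]=[N-])C(=O)OCC[Si](C)(C)C | intermediate
23 | 2-(trimethylsilyl)ethyl 3-methoxy-2-(oxomethylidene)but-3-enoate (vinylketene) | COC(=C)C(=C=O)C(=O)OCC[Si](C)(C)C | intermediate (not isolated)
24 | racemic vinylcyclobutenone: 2-(trimethylsilyl)ethyl 2-(ring A aryloxy)-1-(1-methoxyvinyl)-3-(3-methylbut-2-enyl)-4-oxocyclobut-2-ene-1-carboxylate | O=C1C(CC=C(C)C)=C(Oc2c(CC=C(C)C)c(OCOC)c3OC(C)(C)C=Cc3c2OCOC)C1(C(=C)OC)C(=O)OCC[Si](C)(C)C | intermediate (not isolated)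
25 | dienylketene with the ketenyl and methoxyvinyl groups cis on the central double bond | O=C=C(CC=C(C)C)/C(Oc1c(CC=C(C)C)c(OCOC)c2OC(C)(C)C=Cc2c1OCOC)=C(\C(=C)OC)C(=O)OCC[Si](C)(C)C | intermediate (not isolated)
26 | cyclohexa-2,4-dienone tautomer of 27 | O=C1CC(OC)=C(C(=O)OCC[Si](C)(C)C)C(Oc2c(CC=C(C)C)c(OCOC)c3OC(C)(C)C=Cc3c2OCOC)=C1CC=C(C)C | intermediate (not isolated)
27 | 2-(trimethylsilyl)ethyl 2-{[5,8-bis(methoxymethoxy)-2,2-dimethyl-7-(3-methylbut-2-enyl)-2H-chromen-6-yl]oxy}-4-hydroxy-6-methoxy-3-(3-methylbut-2-enyl)benzoate | COc1cc(O)c(CC=C(C)C)c(Oc2c(CC=C(C)C)c(OCOC)c3OC(C)(C)C=Cc3c2OCOC)c1C(=O)OCC[Si](C)(C)C | intermediate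
28 | 2-(trimethylsilyl)ethyl 2-{[5,8-dihydroxy-2,2-dimethyl-7-(3-methylbut-2-enyl)-2H-chromen-6-yl]oxy}-4-hydroxy-6-methoxy-3-(3-methylbut-2-enyl)benzoate | COc1cc(O)c(CC=C(C)C)c(Oc2c(CC=C(C)C)c(O)c3OC(C)(C)C=Cc3c2O)c1C(=O)OCC[Si](C)(C)C | intermediate
29 | 2-{[5,8-dihydroxy-2,2-dimethyl-7-(3-methylbut-2-enyl)-2H-chromen-6-yl]oxy}-4-hydroxy-6-methoxy-3-(3-methylbut-2-enyl)benzoic acid | COc1cc(O)c(CC=C(C)C)c(Oc2c(CC=C(C)C)c(O)c3OC(C)(C)C=Cc3c2O)c1C(=O)O | intermediate
30 | depsidone methyl ether (target with OMe on ring B ortho to the lactone carbonyl) | CC(C)=CCc1c(O)c2c(c3c1Oc1c(CC=C(C)C)c(O)cc(OC)c1C(=O)O3)C=CC(C)(C)O2 | intermediate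
31 | CNP0263700.0 | CC(C)=CCc1c(O)c2c(c3c1Oc1c(CC=C(C)C)c(O)cc(O)c1C(=O)O3)C=CC(C)(C)O2 | target

**Step count**

Total: 15 steps. Longest linear sequence: 12 steps (steps 1–7, then 11–15); steps 8–10 form the three-step side branch to 22.

**Steps most likely to fail**

Step 11 (Proposed new method). The ester on the ketene carbon gives 23 acylketene character, so the zwitterion or the ring-opened ketene may close through the ester oxygen to a pyranone instead of forming the carbocycle, and irradiation may also ring-open the chromene. The fallback uses known chemistry, a nucleophilic aromatic substitution that makes the diaryl ether from a finished ring B; it sets out from phenol 9 and returns to the route at acid 29. Commercial 3-fluoro-5-methoxyphenol is protected with MOMCl and iPr2NEt to give 1-fluoro-3-methoxy-5-(methoxymethoxy)benzene F1. Lithiation between fluorine and the MOM ether (n-BuLi, THF, −78 °C) and copper-catalysed alkylation with prenyl bromide give 1-fluoro-5-methoxy-3-(methoxymethoxy)-2-(3-methylbut-2-enyl)benzene F2. A second lithiation between fluorine and methoxy with lithium 2,2,6,6-tetramethylpiperidide at −78 °C, quenched with allyl chloroformate, gives allyl 2-fluoro-6-methoxy-4-(methoxymethoxy)-3-(3-methylbut-2-enyl)benzoate F3. The phenoxide of 9 displaces the ester-activated fluoride (Cs2CO3, DMSO, 100 °C) to give the allyl ester diaryl ether with three MOM groups F4. HCl in methanol removes the MOM groups to give the allyl ester triol F5, and Pd(PPh3)4 with morpholine cleaves the allyl ester to 29.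

Step 7. The hindered lithium acetylide may alkylate slowly or at the tertiary end of prenyl bromide, and the ynol ether may isomerise or hydrate during isolation. The fallback builds the alkynyl ether with the prenyl group already on the two-carbon unit; it sets out from phenol 9 and returns at ynol ether 14. Commercial 4-methylpent-3-en-1-ol is oxidised with Dess–Martin periodinane and NaHCO3 to 4-methylpent-3-enal F6, and CBr4 with PPh3 (Corey–Fuchs olefination) converts it into 1,1-dibromo-5-methylhexa-1,4-diene F7. Copper-catalysed coupling of F7 with 9 (CuI, 2,2'-bipyridine, K3PO4, PhMe, 110 °C) replaces the bromine trans to the chain and gives the (Z)-1-bromoenol ether of the ring A phenol F8, from which KOtBu eliminates HBr to give 14.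

Step 14. With three free hydroxyls present during activation, intermolecular acylation may compete with ring closure, and the ring A hydroquinone may oxidise in air. The fallback activates the carboxyl before the nucleophile is unmasked; it sets out from 27 and returns at lactone 30. TBAF cleaves the TMSE ester of 27 with both MOM groups in place to give the bis-MOM acid F9, and EDC with pentafluorophenol converts it into the bis-MOM pentafluorophenyl ester F10. HCl in methanol then removes the MOM groups to give the pentafluorophenyl ester with free ring A hydroxyls F11 (not isolated), and on neutralisation with NaHCO3 the hydroxyl next to the ether oxygen closes the lactone with loss of pentafluorophenol to give 30.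

**Further compounds**

F1 | step 11 | 1-fluoro-3-methoxy-5-(methoxymethoxy)benzene | COCOc1cc(F)cc(OC)c1
F2 | step 11 | 1-fluoro-5-methoxy-3-(methoxymethoxy)-2-(3-methylbut-2-enyl)benzene | COCOc1cc(OC)cc(F)c1CC=C(C)C
F3 | step 11 | allyl 2-fluoro-6-methoxy-4-(methoxymethoxy)-3-(3-methylbut-2-enyl)benzoate | C=CCOC(=O)c1c(F)c(CC=C(C)C)c(OCOC)cc1OC
F4 | step 11 | allyl 2-{[5,8-bis(methoxymethoxy)-2,2-dimethyl-7-(3-methylbut-2-enyl)-2H-chromen-6-yl]oxy}-6-methoxy-4-(methoxymethoxy)-3-(3-methylbut-2-enyl)benzoate | C=CCOC(=O)c1c(Oc2c(CC=C(C)C)c(OCOC)c3OC(C)(C)C=Cc3c2OCOC)c(CC=C(C)C)c(OCOC)cc1OC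
F5 | step 11 | allyl 2-{[5,8-dihydroxy-2,2-dimethyl-7-(3-methylbut-2-enyl)-2H-chromen-6-yl]oxy}-4-hydroxy-6-methoxy-3-(3-methylbut-2-enyl)benzoate | C=CCOC(=O)c1c(Oc2c(CC=C(C)C)c(O)c3OC(C)(C)C=Cc3c2O)c(CC=C(C)C)c(O)cc1OC
F6 | step 7 | 4-methylpent-3-enal | CC(C)=CCC=O
F7 | step 7 | 1,1-dibromo-5-methylhexa-1,4-diene | BrC(Br)=CCC=C(C)C
F8 | step 7 | 6-{[(Z)-1-bromo-5-methylhexa-1,4-dien-1-yl]oxy}-5,8-bis(methoxymethoxy)-2,2-dimethyl-7-(3-methylbut-2-enyl)-2H-chromene | Br/C(Oc1c(CC=C(C)C)c(OCOC)c2OC(C)(C)C=Cc2c1OCOC)=C\CC=C(C)C
F9 | step 14 | 2-{[5,8-bis(methoxymethoxy)-2,2-dimethyl-7-(3-methylbut-2-enyl)-2H-chromen-6-yl]oxy}-4-hydroxy-6-methoxy-3-(3-methylbut-2-enyl)benzoic acid | COc1cc(O)c(CC=C(C)C)c(Oc2c(CC=C(C)C)c(OCOC)c3OC(C)(C)C=Cc3c2OCOC)c1C(=O)O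
F10 | step 14 | pentafluorophenyl ester of F9 | COc1cc(O)c(CC=C(C)C)c(Oc2c(CC=C(C)C)c(OCOC)c3OC(C)(C)C=Cc3c2OCOC)c1C(=O)Oc1c(F)c(F)c(F)c(F)c1F
F11 | step 14 | pentafluorophenyl 2-{[5,8-dihydroxy-2,2-dimethyl-7-(3-methylbut-2-enyl)-2H-chromen-6-yl]oxy}-4-hydroxy-6-methoxy-3-(3-methylbut-2-enyl)benzoate | COc1cc(O)c(CC=C(C)C)c(Oc2c(CC=C(C)C)c(O)c3OC(C)(C)C=Cc3c2O)c1C(=O)Oc1c(F)c(F)c(F)c(F)c1F
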